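## Structural features

The target is a longipinane sesquiterpenoid: a tricyclo[5.4.0.0^{2,8}]undecane in which the cyclobutane C4–C5–C11–C10 has both diagonals bridged. C4···C11 is bridged by C3–C2–C1 (cyclohexanone ring, a bicyclo[3.1.1]heptane) and C5···C10 by C6–C7–C8–C9 (a bicyclo[4.1.1]octane). C10 is quaternary (CH3, C4, C9, C11) and C6 is a gem-dimethyl carbon, so the oxygenated carbons C7–C9 lie between two fully substituted centres. There are eight stereocentres (C3, C4, C5, C7, C8, C9, C10, C11), seven of them contiguous. The C7 hydroxyl is trans to the cis C8/C9 oxygens, and the C3 methyl lies anti to the C10 bridge. The fragile groups are the two (Z)-2-methylbut-2-enoates (Z→E isomerisation to tiglates, acyl migration to the free C7–OH) and the strained four-membered ring next to the C1 carbonyl. The real difficulty is the doubly bridged cyclobutane with its quaternary C10: cutting either pair of opposite cyclobutane bonds leaves an eleven-membered ring, so a simple intramolecular [2+2] is not available. The key step exploits the 1,4-dioxygen pattern O=C1–C11–C10–C9–O across the cyclobutane bond C10–C11. With C9 as a ketone this bond is the product of an oxidative coupling of two enolates, and cutting it leaves a cis-fused bicyclo[5.4.0]undecane that comes from a Diels–Alder adduct.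

## Logic of the disconnections

18 ⇒ 17 ⇒ 16: the two ester C–O bonds at C8 and C9 and the O–Si bond at C7 are cut. The angelates are the most fragile groups and are therefore introduced last. The forward step must acylate two hindered secondary alcohols without Z→E isomerisation while C7–OH stays masked.

16 ⇒ 15: the C8–O and C9–O bonds are cut together. A cis-diol maps onto a C8=C9 alkene, and the allylic C7 oxygen is the only nearby element that distinguishes the two alkene faces. The forward step must add anti to the C7 silyloxy group.

15 ⇒ 14 ⇒ 12: the allylic alcohol (C7–OH, C8=C9) is traced back to a 7,8-epoxy-9-ketone. This returns C9 to the ketone level, which is what acidifies C10 for the key step. The forward step must transpose with retention at C7 and tolerate the C1 ketone.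

12 ⇒ 11: the C3–CH3 bond is cut. The resulting enone is needed anyway to direct enolisation to C11, and conjugate addition from the face away from the C10 bridge sets C3. The forward step must select the strained enone over the epoxy ketone.

11 ⇒ 9: the bond C10–C11 is cut. This removes the cyclobutane, both bridged ring systems, the quaternary centre and two stereocentres in one operation, and leaves a cis-fused bicycle with two ketones. The forward step must enolise only at C10 and C11 and close a four-membered ring.

9 ⇒ 8 ⇒ 7: the C2=C3 double bond is traced to a regiodefined enol silane and the epoxide to the C7=C8 enone. The epoxide is placed on the bicycle because there the two enone faces differ (convex versus concave), whereas in the tricycle they are nearly equivalent. The forward step must attack C7 from the face of the ring-fusion hydrogens.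

7 ⇒ 6 ⇒ 4: the C10–CH3 bond is cut, then C10 itself is excised from between C4 and C9. This contracts the seven-membered enone to a cyclohexenone whose α,β-positions are C4 and C5. The forward ring expansion must migrate C4 and not the vinylic C8.

4 ⇒ 2 + 3: the bonds C3–C4 and C5–C11 are cut. This is a Diels–Alder disconnection that delivers the cis ring fusion and, through desymmetrisation of 3, the absolute configuration. The forward step must choose one enantiotopic C=C face, give the "para" regiochemistry and stop after one addition.

2 ⇒ 1: the O–Si bond is cut; 2 is the enol silane of 1.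

## Other disconnections considered

Alternative 1: the first idea for a cyclobutane is an enone–alkene [2+2] photocycloaddition. The cut is C5–C11 and C4–C10. The forward key step is irradiation of the acyclic trienone A1, in which the enone C10=C11–C1=O and the alkene C4=C5 are joined by C1–C2–C3, to give the bicyclo[3.1.1]heptanone A2; ring-closing metathesis would then form C8=C9. The two alkenes are 1,6-related, and for this tether length the normal mode of closure is the 1,2-fused one, so the crossed mode needed here is expected to be the minor pathway. C3 and C7 would have to be set separately in an acyclic chain, and the quaternary C10 would be formed at a fully substituted enone carbon. The chosen plan makes the same ring from a rigid bicycle in which only one closure is geometrically possible.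

Alternative 2: chiral pool. The core of 18 contains the skeleton of (1R,5R)-(+)-verbenone A3. The cut is the whole four-carbon bridge C6–C9; the forward key steps would be functionalisation of the cyclobutane C5–H and of the anti methyl group on C10, then metathesis of the divinyl compound A4. Neither of these C–H bonds has a neighbouring handle, so several steps of uncertain selectivity would precede any ring formation. Hydrogenation of the C2=C3 bond would also be expected to occur from the open C5 face and so place the C3 methyl syn to C10, the opposite of 18. The chosen plan builds the cyclobutane from functionality that is already in place.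

Alternative 3: sigmatropic ring contraction. The cut is again C10–C11, but through an Ireland–Claisen rearrangement of the bridged lactone A5, whose carbonyl carbon becomes the C10 substituent in the acid A6. A [3,3] shift through the enforced boat places the carboxyl cis to C1, as the C10 methyl of 18 requires. However, the exothermicity of an ester-enolate Claisen rearrangement (about 30 kcal/mol) is of the same order as the strain being created (estimated above 40 kcal/mol for the tricycle), so the step is thermodynamically marginal. The carboxyl of A6 would need three or four further steps to become CH3, and A5 itself needs five contiguous stereocentres on a cyclohexene. The oxidative coupling is driven by two irreversible electron transfers and needs no carbon-level correction afterwards.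

Key step: step 7

Remark: atoms are numbered as in longipinane (C1 ketone carbon, C2 CH2, C3 CH–CH3, C4/C5/C11/C10 cyclobutane, C6 CMe2, C7 CH–OH, C8 and C9 CH–O-angeloyl); the same numbers are used for the bicyclic (10,11-seco) intermediates.

## Route

Step 1
Reactants: 1 but-3-en-2-one
Product: 2 2-[(triisopropylsilyl)oxy]buta-1,3-diene
Conditions: TIPSOTf, Et3N, Et2O, 0 °C → rt
Reagents that add atoms: triisopropylsilyl trifluoromethanesulfonate, CC(C)[Si](C(C)C)(C(C)C)OS(=O)(=O)C(F)(F)F
Why: Soft enolisation of the methyl ketone and O-silylation give the cross-conjugated 2-silyloxy diene (silyl dienol ether formation); the TIPS group makes the later enol silane robust.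

Step 2
Reactants: 2 2-[(triisopropylsilyl)oxy]buta-1,3-diene; 3 4,4-dimethylcyclohexa-2,5-dien-1-one
Product: 4 (4aR,8aS)-4,4-dimethyl-6-[(triisopropylsilyl)oxy]-4a,5,8,8a-tetrahydronaphthalen-1(4H)-one (cis-fused)
Conditions: 3 (2 equiv), (S)-o-tolyl oxazaborolidine·AlBr3 (10 mol %), CH2Cl2, −78 → −40 °C
Reagents that add atoms: none
Why: Catalytic enantioselective Diels–Alder reaction that desymmetrises 3; the nucleophilic CH2 terminus next to C–OSi (C11) bonds to the enone β-carbon (C5), suprafacial addition gives the cis fusion, and the chiral Lewis acid selects one enantiotopic C=C face and so sets C4 and C5 (the catalyst antipode is used if the sense of induction is opposite to that needed).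

Step 3
Reactants: 4 (4aR,8aS)-4,4-dimethyl-6-[(triisopropylsilyl)oxy]-4a,5,8,8a-tetrahydronaphthalen-1(4H)-one
Product: 6 cis-9,9-dimethyl-2-[(triisopropylsilyl)oxy]-1,4,4a,5,9,9a-hexahydro-6H-benzo[7]annulen-6-one (C9 ketone, C7=C8, C10H2), via α-trimethylsilyl ketone 5 (not isolated)
Conditions: TMSCHN2, Sc(OTf)3 (10 mol %), CH2Cl2/toluene, −40 → 0 °C; then K2CO3 (cat.), MeOH, 0 °C
Reagents that add atoms: (trimethylsilyl)diazomethane, C[Si](C)(C)C=[N+]=[N-]
Why: Lewis-acid-catalysed diazoalkane homologation (Tiffeneau–Demjanov type); the sp3 ring-fusion carbon C4 should migrate with retention in preference to the vinylic C8, which inserts C10 between C4 and C9 and keeps the enone conjugated; methanolysis cleaves the C–Si bond.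

Step 4
Reactants: 6 cis-9,9-dimethyl-2-[(triisopropylsilyl)oxy]-1,4,4a,5,9,9a-hexahydro-6H-benzo[7]annulen-6-one
Product: 7 cis-5,9,9-trimethyl-2-[(triisopropylsilyl)oxy]-1,4,4a,5,9,9a-hexahydro-6H-benzo[7]annulen-6-one (C10 methyl, both C10 epimers)
Conditions: LDA, THF, −78 °C; MeI, −78 → −40 °C
Reagents that add atoms: iodomethane, CI
Why: Kinetic α'-deprotonation of the enone (C10 is its only enolisable position, C6 being quaternary) and C-methylation; the C10 configuration is irrelevant because C10 is planarised again in step 7.

Step 5
Reactants: 7 cis-5,9,9-trimethyl-2-[(triisopropylsilyl)oxy]-1,4,4a,5,9,9a-hexahydro-6H-benzo[7]annulen-6-one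
Product: 8 7,8-epoxide of 7 (7,8-epoxy-5,9,9-trimethyl-2-[(triisopropylsilyl)oxy]-1,4,4a,5,7,8,9,9a-octahydro-6H-benzo[7]annulen-6-one; epoxide oxygen syn to H-5 and H-4)
Conditions: t-BuOOH, Triton B (cat.), THF, 0 °C
Reagents that add atoms: tert-butyl hydroperoxide, CC(C)(C)OO
Why: Weitz–Scheffer nucleophilic epoxidation; the hydroperoxide should add to C7 on the convex face of the cis-fused bicycle (the face of the ring-fusion hydrogens, away from the C5–C11 bond), which fixes the C7–O configuration; the electron-rich enol silane is not attacked by a nucleophilic oxidant.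

Step 6
Reactants: 8 7,8-epoxy-5,9,9-trimethyl-2-[(triisopropylsilyl)oxy]-1,4,4a,5,7,8,9,9a-octahydro-6H-benzo[7]annulen-6-one
Product: 9 cis-fused 7,8-epoxy-5,9,9-trimethyl-4a,5,7,8,9,9a-hexahydro-1H-benzo[7]annulene-2,6-dione (C1 enone with C2=C3, C9 epoxy ketone)
Conditions: Pd(OAc)2 (1.1 equiv), MeCN, 40 °C
Reagents that add atoms: none
Why: Saegusa–Ito oxidation of the regiodefined enol silane from the cycloaddition places the double bond at C2=C3; this enone later directs enolisation to C11 and accepts the C3 methyl.

Step 7
Reactants: 9 cis-fused 7,8-epoxy-5,9,9-trimethyl-4a,5,7,8,9,9a-hexahydro-1H-benzo[7]annulene-2,6-dione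
Product: 11 7,8-epoxy-12-norlongipin-2-ene-1,9-dione (tricyclic; epoxide oxygen anti to C11, C10 methyl on the face of the C1–C3 bridge), via dilithium bis-enolate 10 (not isolated)
Conditions: 9 added to LDA (2.3 equiv), THF (0.005 M), −78 → −40 °C; then Fe(acac)3 (2.2 equiv), THF, −78 → 0 °C
Reagents that add atoms: none
Why: Two kinetic α'-deprotonations (the enone at C11, the epoxy ketone at C10; neither carbonyl has another accessible acidic site) give bis-enolate 10, in which the cis ring fusion holds C10 (axial on C4) and C11 in a 1,3-diaxial-like contact. Fe(III) oxidises one enolate to an α-keto radical that adds to the other enolate carbon (4-exo-trig) and a second Fe(III) oxidises the resulting ketyl; this is an intramolecular oxidative enolate coupling, the known way from two carbonyl α-carbons to a 1,4-diketone, applied here to a four-membered ring. The single new bond C10–C11 closes the cyclobutane and with it both the bicyclo[3.1.1]heptane and the bicyclo[4.1.1]octane. C10 (quaternary) and C11 are set by the tether: C11 can reach C10 only on the face of the seven-membered ring that carries the C5–C11 bond, so the methyl group is forced to the other face whichever C10 epimer of 9 is used. Both enolates are cross-conjugated, so spin and charge reside only on C10, C11 and oxygen, and C8 is an sp3 epoxide carbon; a five-membered closure at C8, which an allylic or linear dienolate system would offer, is therefore not available. The strain of the product (estimated near 40 kcal/mol) is paid by two irreversible electron transfers, and the product cannot revert or epimerise because enolisation at the bridgeheads C10 and C11 would violate Bredt's rule. The step needs double deprotonation to outrun aldol addition of the first enolate to the second carbonyl (such ketone aldolates should revert under excess amide base) and high dilution to suppress intermolecular coupling.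

Step 8
Reactants: 11 7,8-epoxy-12-norlongipin-2-ene-1,9-dione
Product: 12 7,8-epoxylongipinane-1,9-dione (C3 methyl anti to the C10 bridge)
Conditions: Me2Zn, Cu(OTf)2 (5 mol %), P(OEt)3 (10 mol %), toluene, −30 → 0 °C; aq. NH4Cl
Reagents that add atoms: dimethylzinc, C[Zn]C
Why: Copper-catalysed conjugate addition; the methyl group should enter C3 from the face that carries only H-5, away from the C10 methyl that shields the other face of the bicyclo[3.1.1]heptenone, which sets C3; a dialkylzinc with catalytic copper should leave the epoxy ketone untouched.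

Step 9
Reactants: 12 7,8-epoxylongipinane-1,9-dione
Product: 14 7-hydroxylongipin-8-en-1-one (C7–OH anti to C11), via epoxy hydrazone 13 (not isolated)
Conditions: N2H4·H2O (1.5 equiv), AcOH (cat.), MeOH, 0 °C → rt; aq. citric acid work-up
Reagents that add atoms: none
Why: Wharton transposition: the C9 hydrazone opens the epoxide to an alkenyl diazene that loses N2, giving the C7 allylic alcohol and the C8=C9 alkene; the C7–O bond is not touched, so its configuration from step 5 is retained, while hydrazone formation at C1 is reversible and should be drained by the irreversible pathway or hydrolysed on acidic work-up.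

Step 10
Reactants: 14 7-hydroxylongipin-8-en-1-one
Product: 15 7-(triethylsilyloxy)longipin-8-en-1-one
Conditions: TESOTf, 2,6-lutidine, CH2Cl2, −78 °C
Reagents that add atoms: triethylsilyl trifluoromethanesulfonate, CC[Si](CC)(CC)OS(=O)(=O)C(F)(F)F
Why: Silylation of the hindered allylic alcohol with a silyl triflate and a hindered base; the TES ether masks C7–OH during acylation and can be removed under acidic fluoride at the end.

Step 11
Reactants: 15 7-(triethylsilyloxy)longipin-8-en-1-one
Product: 16 8,9-dihydroxy-7-(triethylsilyloxy)longipinan-1-one (8,9-cis-diol syn to C11, trans to the C7 oxygen)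
Conditions: OsO4 (5 mol %), NMO, acetone/H2O, rt
Reagents that add atoms: N-methylmorpholine N-oxide, C[N+]1([O-])CCOCC1; water, O
Why: Upjohn dihydroxylation; OsO4 should add to the C8=C9 face anti to the allylic C7 silyloxy group, the only nearby element that differentiates the two faces, which sets C8 and C9.

Step 12
Reactants: 16 8,9-dihydroxy-7-(triethylsilyloxy)longipinan-1-one
Product: 17 1-oxo-7-(triethylsilyloxy)longipinane-8,9-diyl bis[(2Z)-2-methylbut-2-enoate]
Conditions: angelic acid, 2,4,6-trichlorobenzoyl chloride, Et3N, toluene, rt; then 16, toluene, 80 °C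
Reagents that add atoms: (Z)-2-methylbut-2-enoic acid (angelic acid), C/C=C(/C)C(=O)O
Why: Yamaguchi-type mixed-anhydride esterification run without nucleophilic catalyst or alkoxide, conditions under which the angeloyl group is transferred to hindered secondary alcohols without Z→E isomerisation.

Step 13
Reactants: 17 1-oxo-7-(triethylsilyloxy)longipinane-8,9-diyl bis[(2Z)-2-methylbut-2-enoate]
Product: 18 (3R,4S,5S,7S,8R,9S,10R,11R)-7-hydroxy-1-oxolongipinane-8,9-diyl bis[(2Z)-2-methylbut-2-enoate] (CNP0344448.1)
Conditions: HF·pyridine, pyridine, THF, 0 °C → rt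
Reagents that add atoms: none
Why: Fluoride-mediated cleavage of the silyl ether under buffered acidic conditions, which avoids base-induced acyl migration to C7–OH and angelate-to-tiglate isomerisation.

## Compound list

1 | but-3-en-2-one (methyl vinyl ketone) | C=CC(C)=O | starting material
2 | 2-[(triisopropylsilyl)oxy]buta-1,3-diene | C=CC(=C)O[Si](C(C)C)(C(C)C)C(C)C | intermediate
3 | 4,4-dimethylcyclohexa-2,5-dien-1-one | CC1(C)C=CC(=O)C=C1 | starting material
4 | (4aR,8aS)-4,4-dimethyl-6-[(triisopropylsilyl)oxy]-4a,5,8,8a-tetrahydronaphthalen-1(4H)-one | O=C1C=CC(C)(C)[C@H]2[C@@H]1CC=C(O[Si](C(C)C)(C(C)C)C(C)C)C2 | intermediate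
5 | 5-(trimethylsilyl) derivative of 6 (C10–SiMe3) | O=C1C=CC(C)(C)[C@H]2[C@H](CC=C(O[Si](C(C)C)(C(C)C)C(C)C)C2)C1[Si](C)(C)C | intermediate (not isolated)
6 | cis-9,9-dimethyl-2-[(triisopropylsilyl)oxy]-1,4,4a,5,9,9a-hexahydro-6H-benzo[7]annulen-6-one | O=C1C=CC(C)(C)[C@H]2[C@H](CC=C(O[Si](C(C)C)(C(C)C)C(C)C)C2)C1 | intermediate
7 | cis-5,9,9-trimethyl-2-[(triisopropylsilyl)oxy]-1,4,4a,5,9,9a-hexahydro-6H-benzo[7]annulen-6-one (C10 epimers) | O=C1C=CC(C)(C)[C@H]2[C@H](CC=C(O[Si](C(C)C)(C(C)C)C(C)C)C2)C1C | intermediate
8 | 7,8-epoxy-5,9,9-trimethyl-2-[(triisopropylsilyl)oxy]-1,4,4a,5,7,8,9,9a-octahydro-6H-benzo[7]annulen-6-one (epoxide O syn to the ring-fusion H atoms) | O=C1[C@H]3O[C@H]3C(C)(C)[C@H]2[C@H](CC=C(O[Si](C(C)C)(C(C)C)C(C)C)C2)C1C | intermediate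
9 | cis-fused 7,8-epoxy-5,9,9-trimethyl-4a,5,7,8,9,9a-hexahydro-1H-benzo[7]annulene-2,6-dione | O=C1[C@H]3O[C@H]3C(C)(C)[C@H]2[C@H](C=CC(=O)C2)C1C | intermediate
10 | dilithium bis-enolate of 9 (C1–O/C11 and C9–O/C10) | [Li+].[Li+].[O-]C1=C(C)[C@H]2C=CC([O-])=C[C@H]2C(C)(C)[C@@H]3O[C@H]13 | intermediate (not isolated)
11 | 7,8-epoxy-12-norlongipin-2-ene-1,9-dione | O=C1[C@H]4O[C@H]4C(C)(C)[C@H]2[C@@H]3C=CC(=O)[C@H]2[C@]13C | intermediate
12 | 7,8-epoxylongipinane-1,9-dione | O=C1[C@H]4O[C@H]4C(C)(C)[C@H]2[C@@H]3[C@H](C)CC(=O)[C@H]2[C@]13C | intermediate
13 | C9 hydrazone of 12 | NN=C1[C@H]4O[C@H]4C(C)(C)[C@H]2[C@@H]3[C@H](C)CC(=O)[C@H]2[C@]13C | intermediate (not isolated)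
14 | 7-hydroxylongipin-8-en-1-one | C1=C[C@@H](O)C(C)(C)[C@H]2[C@@H]3[C@H](C)CC(=O)[C@H]2[C@]13C | intermediate
15 | 7-(triethylsilyloxy)longipin-8-en-1-one | C1=C[C@@H](O[Si](CC)(CC)CC)C(C)(C)[C@H]2[C@@H]3[C@H](C)CC(=O)[C@H]2[C@]13C | intermediate
16 | 8,9-dihydroxy-7-(triethylsilyloxy)longipinan-1-one | O[C@@H]1[C@@H](O[Si](CC)(CC)CC)C(C)(C)[C@H]2[C@@H]3[C@H](C)CC(=O)[C@H]2[C@]3(C)[C@@H]1O | intermediate
17 | 1-oxo-7-(triethylsilyloxy)longipinane-8,9-diyl bis[(2Z)-2-methylbut-2-enoate] | C/C=C(/C)C(=O)O[C@@H]1[C@@H](O[Si](CC)(CC)CC)C(C)(C)[C@H]2[C@@H]3[C@H](C)CC(=O)[C@H]2[C@]3(C)[C@@H]1OC(=O)/C(C)=C\C | intermediate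
18 | (3R,4S,5S,7S,8R,9S,10R,11R)-7-hydroxy-1-oxolongipinane-8,9-diyl bis[(2Z)-2-methylbut-2-enoate] | C/C=C(/C)C(=O)O[C@@H]1[C@@H](O)C(C)(C)[C@H]2[C@@H]3[C@H](C)CC(=O)[C@H]2[C@]3(C)[C@@H]1OC(=O)/C(C)=C\C | target

## Step count and least certain steps

Total: 13 steps. Longest linear sequence: 13 steps (1 → 18); 3 enters at step 2.

Step 7 (key step). Most likely to go wrong: aldol closure of the first-formed enolate onto the second carbonyl before the tertiary C10–H is removed, intermolecular coupling, or α-oxygenation by the oxidant instead of C–C bond formation; the four-membered closure is slow because strain develops in the transition state. Fallback, from 9 back to 11, by two-electron chemistry: double enol silylation (LDA with TMSCl present, −78 °C) gives the bis(trimethylsilyl enol ether) F1. One equivalent of NBS should brominate the less hindered, more nucleophilic silyloxydiene terminus C11 to give the α'-bromo enone F2, which keeps the C9 enol silane. CsF in MeCN then frees the C10 enolate, which displaces bromide (4-exo-tet alkylation at an α-keto carbon) to give 11.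

Step 2. Most likely to go wrong: slow cycloaddition at the β-carbon next to the quaternary centre, a second addition to the remaining enone, or insufficient discrimination of the enantiotopic faces. Fallback, from 2 and 3 back to 4: an achiral Lewis acid (EtAlCl2) gives 4 together with its enantiomer ent-4 F3. Catalyst-controlled CBS reduction of the enone carbonyl turns the racemate into the diastereomeric allylic alcohols F4 (from 4) and F5 (from F3), which are separated. MnO2 oxidation of the allylic alcohol F4 returns 4.

Step 3. Most likely to go wrong: competing migration of the vinylic carbon, dipolar addition of the diazoalkane to the enone C=C, or loss of the enol silane under Lewis acid. Fallback, from 4 back to 7: homologation with ethyl diazoacetate and BF3·OEt2, a reagent class for which migration of the sp3 carbon of cyclic enones is the expected course, gives the β-keto ester F6. C-Methylation (K2CO3, MeI) gives the quaternary β-keto ester F7, and Krapcho dealkoxycarbonylation (LiCl, wet DMSO, 140 °C) gives 7.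

Step 5. Most likely to go wrong: poor facial selectivity on the flexible seven-membered enone, so that the C7 configuration is not controlled. Fallback, from 4 back to 8, by changing the order: the rigid cis-decalin enone 4 is epoxidised first (t-BuOOH, Triton B), where the convex face is well defined, to give the epoxy ketone F8. Ring expansion with TMSCHN2 (the oxiranyl carbon is a poor migrating group, so C4 should migrate) gives the seven-membered epoxy ketone F9, and α'-methylation (LDA, MeI) gives 8.

Step 9. Most likely to go wrong: persistent hydrazone or azine formation at the C1 ketone while condensation at the hindered C9 carbonyl is slow. Fallback, from 11 back to 14: the zinc enolate of the conjugate addition is trapped with TBSOTf to give the C1 silyl enol ether F10. The Wharton transposition then gives the allylic alcohol F11 with C1 still masked, and TBAF/AcOH releases the ketone to give 14.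

Step 12. Most likely to go wrong: incomplete acylation of the neopentyl C9 hydroxyl, Z→E isomerisation under forcing conditions, or silyl migration from C7. Fallback, from 16 back to 17, by building the Z-alkene on the ester: esterification with 2-[bis(2,2,2-trifluoroethoxy)phosphoryl]propanoic acid (EDC, DMAP) gives the bis(phosphonopropanoate) F12. A Still–Gennari olefination with acetaldehyde (KHMDS, 18-crown-6, −78 °C) then gives the (Z)-2-methylbut-2-enoates of 17.

## Further compounds

F1 | step 7 | bis(trimethylsilyl enol ether) of 9 | C[Si](C)(C)OC1=C(C)[C@H]2C=CC(O[Si](C)(C)C)=C[C@H]2C(C)(C)[C@@H]3O[C@H]13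
F2 | step 7 | C11-bromo enone with C9 trimethylsilyl enol ether | C[Si](C)(C)OC1=C(C)[C@H]2C=CC(=O)C(Br)[C@H]2C(C)(C)[C@@H]3O[C@H]13
F3 | step 2 | ent-4, (4aS,8aR)-4,4-dimethyl-6-[(triisopropylsilyl)oxy]-4a,5,8,8a-tetrahydronaphthalen-1(4H)-one | O=C1C=CC(C)(C)[C@@H]2[C@H]1CC=C(O[Si](C(C)C)(C(C)C)C(C)C)C2
F4 | step 2 | allylic alcohol from CBS reduction of 4 | O[C@@H]1C=CC(C)(C)[C@H]2[C@@H]1CC=C(O[Si](C(C)C)(C(C)C)C(C)C)C2
F5 | step 2 | diastereomeric allylic alcohol from CBS reduction of F3 | O[C@@H]1C=CC(C)(C)[C@@H]2[C@H]1CC=C(O[Si](C(C)C)(C(C)C)C(C)C)C2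
F6 | step 3 | ethyl ester of the 5-carboxylic acid of 6 (β-keto ester at C10) | O=C1C=CC(C)(C)[C@H]2[C@H](CC=C(O[Si](C(C)C)(C(C)C)C(C)C)C2)C1C(=O)OCC
F7 | step 3 | C10-methylated β-keto ester | O=C1C=CC(C)(C)[C@H]2[C@H](CC=C(O[Si](C(C)C)(C(C)C)C(C)C)C2)C1(C)C(=O)OCC
F8 | step 5 | 2,3-epoxide of 4 (epoxide O syn to the ring-fusion H atoms) | O=C1[C@H]3O[C@H]3C(C)(C)[C@H]2[C@@H]1CC=C(O[Si](C(C)C)(C(C)C)C(C)C)C2
F9 | step 5 | 7,8-epoxide of 6 | O=C1[C@H]3O[C@H]3C(C)(C)[C@H]2[C@H](CC=C(O[Si](C(C)C)(C(C)C)C(C)C)C2)C1
F10 | step 9 | C1 tert-butyldimethylsilyl enol ether of 12 | O=C1[C@H]4O[C@H]4C(C)(C)[C@H]2[C@@H]3[C@H](C)C=C(O[Si](C)(C)C(C)(C)C)[C@H]2[C@]13C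
F11 | step 9 | C1 tert-butyldimethylsilyl enol ether of 14 | C1=C[C@@H](O)C(C)(C)[C@H]2[C@@H]3[C@H](C)C=C(O[Si](C)(C)C(C)(C)C)[C@H]2[C@]13C
F12 | step 12 | 8,9-bis{2-[bis(2,2,2-trifluoroethoxy)phosphoryl]propanoate} of 16 | CC(C(=O)O[C@@H]1[C@@H](O[Si](CC)(CC)CC)C(C)(C)[C@H]2[C@@H]3[C@H](C)CC(=O)[C@H]2[C@]3(C)[C@@H]1OC(=O)C(C)P(=O)(OCC(F)(F)F)OCC(F)(F)F)P(=O)(OCC(F)(F)F)OCC(F)(F)F
A1 | alternative 1 | acyclic trienone photosubstrate | C=C[C@@H](O[Si](C)(C)C(C)(C)C)C(C)(C)/C=C/[C@H](C)CC(=O)/C=C(\C)C=C
A2 | alternative 1 | crossed photoadduct, bicyclo[3.1.1]heptanone with two vinyl arms | C=C[C@@H](O[Si](C)(C)C(C)(C)C)C(C)(C)[C@H]2[C@@H]3[C@H](C)CC(=O)[C@H]2[C@]3(C)C=C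
A3 | alternative 2 | (1R,5R)-(+)-verbenone | C1[C@@H]2C(C)=CC(=O)[C@H]1C2(C)C
A4 | alternative 2 | divinyl verbenone derivative for ring-closing metathesis | C=C[C@@H](O[Si](C)(C)C(C)(C)C)C(C)(C)[C@H]2[C@@H]3C(C)=CC(=O)[C@H]2[C@]3(C)C=C
A5 | alternative 3 | bridged lactone for Ireland–Claisen ring contraction | O=C1O[C@@H]2[C@@H](C)[C@@H]3[C@H]1C=C[C@@H](O[Si](C)(C)C(C)(C)C)C(C)(C)[C@@H]3C=C2OC
A6 | alternative 3 | ring-contracted tricyclic acid (carboxyl on C10) | C1=C[C@@H](O[Si](C)(C)C(C)(C)C)C(C)(C)[C@H]2[C@@H]3[C@H](C)C=C(OC)[C@H]2[C@]13C(=O)O
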